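**Retrosynthetic overview**

1. The target is a 2-hydroxy-5-methoxy-1,4-benzoquinone, its only ring, whose C3 carries a pentadecyl chain with a secondary acetate at C2'. C2' lies between two CH2 groups (C1' on the ring, C3' of the chain), which a carbonyl reduction could hardly differentiate.
2. End game: target 17 ⇐ quinonyl acetate 16 (methanolysis of the ring acetate only) ⇐ arene 15 (oxidative demethylation of the two para-related methoxy groups at arene C3/C6, with the side-chain carbon as C1).
3. Key disconnection: C2' is treated as an aldehyde carbon. The acetate O–acyl bond and the C2'–C3' bond of 15 are made in one operation from aldehyde 10, acetyl bromide 13 and tridecylzinc bromide 12 under chiral nickel catalysis.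
4. 10 ⇐ allylarene 8 (alkene cleavage) ⇐ aromatic Claisen rearrangement of allyl ether 5 ⇐ phenol 3 ⇐ Dakin oxidation of aldehyde 1; 12 ⇐ 1-bromotridecane 11 + Zn.
5. No ring is formed in the route; the benzene ring of 1 becomes the quinone ring.

Key step: step 7

Assumption: the sense of induction of the chiral bis(oxazoline) ligand on this substrate cannot be predicted with certainty, so the antipode that gives R at C2' is to be fixed in a test run and the configuration checked by Mosher analysis of a deacetylated sample.

**Step 1**
Reactants: 1 2,4,5-trimethoxybenzaldehyde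
Product: 3 2,4,5-trimethoxyphenol, via 2,4,5-trimethoxyphenyl formate 2 (not isolated)
Conditions: 30% H2O2, cat. H2SO4, MeOH, rt, under Ar
Reagents that add atoms: hydrogen peroxide, OO
Why: Acid-catalysed Dakin oxidation, in which the hydroperoxide adduct of the electron-rich aldehyde undergoes Baeyer–Villiger-type aryl migration to formate 2, which methanol solvolyses to the phenol.

**Step 2**
Reactants: 3 2,4,5-trimethoxyphenol; 4 allyl bromide
Product: 5 1-(allyloxy)-2,4,5-trimethoxybenzene
Conditions: K2CO3, acetone, reflux, under Ar
Reagents that add atoms: none
Why: Williamson ether synthesis of the phenoxide with a reactive allylic bromide, run under argon because the electron-rich phenol is air-sensitive.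

**Step 3**
Reactants: 5 1-(allyloxy)-2,4,5-trimethoxybenzene
Product: 7 2-allyl-3,4,6-trimethoxyphenol, via 6-allyl-2,4,5-trimethoxycyclohexa-2,4-dien-1-one 6 (not isolated)
Conditions: N,N-diethylaniline, 190 °C, under Ar
Reagents that add atoms: none
Why: Aromatic Claisen rearrangement ([3,3]-sigmatropic shift) delivers the allyl group to the only unsubstituted ortho position, and dienone 6 tautomerises to the phenol.

**Step 4**
Reactants: 7 2-allyl-3,4,6-trimethoxyphenol
Product: 8 2-allyl-3,4,6-trimethoxyphenyl acetate
Conditions: Ac2O, pyridine, cat. DMAP, CH2Cl2, 0 °C to rt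
Reagents that add atoms: acetic anhydride, CC(=O)OC(C)=O
Why: DMAP-catalysed O-acetylation masks the phenol so that it cannot form a lactol with the aldehyde made next and so that it later steers the ring oxidation away from the C2 oxygen.

**Step 5**
Reactants: 8 2-allyl-3,4,6-trimethoxyphenyl acetate
Product: 10 2-(2-acetoxy-3,5,6-trimethoxyphenyl)acetaldehyde, via 2-(2,3-dihydroxypropyl)-3,4,6-trimethoxyphenyl acetate 9 (not isolated)
Conditions: OsO4 (cat.), NaIO4, 2,6-lutidine, 1,4-dioxane/H2O, rt; aldehyde used promptly
Reagents that add atoms: osmium tetroxide, O=[Os](=O)(=O)=O (oxygen-transfer catalyst); sodium periodate, [Na+].[O-]I(=O)(=O)=O (stoichiometric oxidant)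
Why: Lemieux–Johnson oxidation, in which catalytic OsO4 dihydroxylates the terminal alkene and NaIO4 cleaves diol 9 in the same pot, 2,6-lutidine limiting over-oxidation of the enolisable arylacetaldehyde.

**Step 6**
Reactants: 11 1-bromotridecane
Product: 12 tridecylzinc bromide
Conditions: Zn dust, I2 (cat.), DMA, 70 °C; titrated solution used directly
Reagents that add atoms: zinc, [Zn]
Why: Direct oxidative insertion of iodine-activated zerovalent zinc into a primary alkyl bromide in a polar amide solvent gives an alkylzinc bromide mild enough to tolerate the ester groups of the coupling partner.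

**Step 7**
Reactants: 10 2-(2-acetoxy-3,5,6-trimethoxyphenyl)acetaldehyde; 13 acetyl bromide; 12 tridecylzinc bromide
Product: 15 (2R)-1-(2-acetoxy-3,5,6-trimethoxyphenyl)pentadecan-2-yl acetate, via racemic 1-bromo-2-(2-acetoxy-3,5,6-trimethoxyphenyl)ethyl acetate 14 (not isolated)
Conditions: AcBr (1.0 equiv), ZnBr2 (1 mol%), CH2Cl2, −20 °C; then NiBr2·glyme (10 mol%), chiral 2,2'-(propane-2,2-diyl)bis(4-substituted oxazoline) L* (12 mol%, antipode giving R), 12 (1.3 equiv in DMA), THF, −10 °C
Reagents that add atoms: none
Why: Proposed new method: acetyl bromide adds across the C=O of 10 to give racemic 14, monovalent nickel abstracts its bromine to leave a planar α-acetoxyalkyl radical (so both enantiomers of 14 converge), and a ligand-bound tridecylnickel species formed by transmetalation from 12 captures the radical and reductively eliminates from trivalent nickel to forge C2'–C3'. The closest known reaction types are the NiBr2·glyme/bis(oxazoline)-catalysed enantioconvergent coupling of the same in situ-made 1-bromoalkyl esters with alkylnickel species generated from an olefin and a hydrosilane, and enantioconvergent nickel-catalysed Negishi couplings of alkylzinc halides with racemic α-phthalimidoalkyl chlorides; what is new is pairing that electrophile class with an alkylzinc nucleophile and using an arylacetaldehyde. No ring is closed. The one new stereocentre (C2', R) is controlled by the chiral ligand on nickel, which recognises the radical through its coordinating acetate carbonyl, so no steric bias between the two flanking methylenes is required. The step needs chemoselectivity for C–Br activation over the aryl and alkyl ester carbonyls and for coupling over loss of HBr to the enol acetate, which the low temperature, the absence of base, the strict 1:1 use of AcBr and the mild organozinc should secure. Since C2' emerges already acetylated, no free carbinol has to be handled or acylated later.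

**Step 8**
Reactants: 15 (2R)-1-(2-acetoxy-3,5,6-trimethoxyphenyl)pentadecan-2-yl acetate
Product: 16 (2R)-1-(2-acetoxy-5-methoxy-3,6-dioxocyclohexa-1,4-dien-1-yl)pentadecan-2-yl acetate
Conditions: (NH4)2Ce(NO3)6 (2.5 equiv), MeCN/H2O, 0 °C
Reagents that add atoms: water, O
Why: Oxidative demethylation by tetravalent cerium (single-electron oxidation, ipso attack of water, loss of methanol) converts the only para-related methoxy pair into the para-quinone, while the weakly donating acetoxy group at C2 is retained and the remote stereocentre is untouched.

**Step 9**
Reactants: 16 (2R)-1-(2-acetoxy-5-methoxy-3,6-dioxocyclohexa-1,4-dien-1-yl)pentadecan-2-yl acetate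
Product: 17 (2R)-1-(2-hydroxy-5-methoxy-3,6-dioxocyclohexa-1,4-dien-1-yl)pentadecan-2-yl acetate
Conditions: NaHCO3 (1.2 equiv), MeOH, 0 °C, short reaction time; then dilute HCl to pH 3
Reagents that add atoms: none
Why: The ring acetate is the ester of a vinylogous carboxylic acid and undergoes base-mediated transesterification with methanol far faster than the secondary alkyl acetate, so chemoselective deacylation leaves C2' and its acetate intact.

**Compound list**

1 | 2,4,5-trimethoxybenzaldehyde | COc1cc(OC)c(C=O)cc1OC | starting material
2 | 2,4,5-trimethoxyphenyl formate | COc1cc(OC)c(OC=O)cc1OC | intermediate (not isolated)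
3 | 2,4,5-trimethoxyphenol | COc1cc(OC)c(O)cc1OC | intermediate
4 | allyl bromide (3-bromoprop-1-ene) | C=CCBr | starting material
5 | 1-(allyloxy)-2,4,5-trimethoxybenzene | C=CCOc1cc(OC)c(OC)cc1OC | intermediate
6 | 6-allyl-2,4,5-trimethoxycyclohexa-2,4-dien-1-one (racemic) | C=CCC1C(=O)C(OC)=CC(OC)=C1OC | intermediate (not isolated)
7 | 2-allyl-3,4,6-trimethoxyphenol | C=CCc1c(O)c(OC)cc(OC)c1OC | intermediate
8 | 2-allyl-3,4,6-trimethoxyphenyl acetate | C=CCc1c(OC(C)=O)c(OC)cc(OC)c1OC | intermediate
9 | 2-(2,3-dihydroxypropyl)-3,4,6-trimethoxyphenyl acetate (racemic) | CC(=O)Oc1c(OC)cc(OC)c(OC)c1CC(O)CO | intermediate (not isolated)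
10 | 2-(2-acetoxy-3,5,6-trimethoxyphenyl)acetaldehyde | CC(=O)Oc1c(OC)cc(OC)c(OC)c1CC=O | intermediate
11 | 1-bromotridecane | CCCCCCCCCCCCCBr | starting material
12 | tridecylzinc bromide | CCCCCCCCCCCCC[Zn]Br | intermediate
13 | acetyl bromide | CC(=O)Br | starting material
14 | 1-bromo-2-(2-acetoxy-3,5,6-trimethoxyphenyl)ethyl acetate (racemic) | CC(=O)OC(Br)Cc1c(OC(C)=O)c(OC)cc(OC)c1OC | intermediate (not isolated)
15 | (2R)-1-(2-acetoxy-3,5,6-trimethoxyphenyl)pentadecan-2-yl acetate | CCCCCCCCCCCCC[C@H](Cc1c(OC(C)=O)c(OC)cc(OC)c1OC)OC(C)=O | intermediate
16 | (2R)-1-(2-acetoxy-5-methoxy-3,6-dioxocyclohexa-1,4-dien-1-yl)pentadecan-2-yl acetate | CCCCCCCCCCCCC[C@H](CC1=C(OC(C)=O)C(=O)C=C(OC)C1=O)OC(C)=O | intermediate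
17 | (2R)-1-(2-hydroxy-5-methoxy-3,6-dioxocyclohexa-1,4-dien-1-yl)pentadecan-2-yl acetate (CNP0332196.1) | CCCCCCCCCCCCC[C@H](CC1=C(O)C(=O)C=C(OC)C1=O)OC(C)=O | target

**Step count**

Total: 9 steps. Longest linear sequence: 8 steps (steps 1–5 and 7–9); step 6 is a one-step branch.

**Steps most likely to fail**

Step 7 (proposed new method). What may go wrong:
- loss of HBr from the bromo ester to the conjugated enol acetate;
- Lewis-acid-assisted ionisation of the bromo ester followed by uncatalysed, non-selective alkyl transfer from zinc;
- ring acylation by acetyl bromide;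
- weak facial discrimination at a radical that carries a bulky 2,6-disubstituted benzyl group.

Fallback (known chemistry, polar carbonyl addition in place of the radical coupling): it sets out from aldehyde 10, with the alkyl group drawn from 11, and returns at 15. 1-Bromotridecane 11 and Mg in Et2O give tridecylmagnesium bromide F1, which with ZnCl2 (0.5 equiv) and 1,4-dioxane to precipitate the magnesium halide gives salt-free ditridecylzinc F2. Catalytic enantioselective addition of F2 to 10 with Ti(OiPr)4 and (1S,2S)-N,N'-bis(trifluoromethanesulfonyl)cyclohexane-1,2-diamine in toluene at −20 °C should give 2-[(2R)-2-hydroxypentadecyl]-3,4,6-trimethoxyphenyl acetate F3. The ligand antipode named is the one expected by analogy with other aldehydes to give R, to be confirmed. Any aryl-to-alkyl acetyl migration at this stage is harmless, because acetylation (Ac2O, pyridine, DMAP) converts either isomer into 15.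

Step 5. What may go wrong:
- over-oxidation during the aqueous periodate stage;
- self-condensation of the enolisable arylacetaldehyde on work-up and chromatography;
- acetyl migration from the phenol oxygen to the transient diol.

Fallback: it sets out from 8 and returns at 10, separating the two oxidations so that the aldehyde is released anhydrously and never purified. Upjohn dihydroxylation (K2OsO2(OH)4 cat., N-methylmorpholine N-oxide, acetone/H2O) gives diol 9, which is isolated and stored as the aldehyde equivalent. Cleavage with silica-supported NaIO4 in CH2Cl2, followed by filtration, should give a dry solution of 10 that is carried cold straight into step 7.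

Step 8. What may go wrong:
- attack of water at the wrong methoxy-bearing carbon, leading to an ortho-quinone from the adjacent methoxy pair;
- nitration or benzylic oxidation by tetravalent cerium;
- uncontrolled partial loss of the ring acetate in the acidic aqueous medium.

Fallback: it sets out from 15 and returns at 16 by a two-stage electrochemical route. Constant-current anodic oxidation at a Pt anode in MeOH (LiClO4 as neutral electrolyte, 2,6-lutidine as proton scavenger, 0 °C) should add methanol across the para positions to give the quinone bisketal (2R)-1-(2-acetoxy-3,3,5,6,6-pentamethoxycyclohexa-1,4-dien-1-yl)pentadecan-2-yl acetate F4. Mild hydrolysis (aqueous AcOH/acetone, rt) then unmasks both carbonyls to give 16.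

**Further compounds**

F1 | step 7 | tridecylmagnesium bromide | CCCCCCCCCCCCC[Mg]Br
F2 | step 7 | ditridecylzinc | CCCCCCCCCCCCC[Zn]CCCCCCCCCCCCC
F3 | step 7 | 2-[(2R)-2-hydroxypentadecyl]-3,4,6-trimethoxyphenyl acetate | CCCCCCCCCCCCC[C@H](Cc1c(OC(C)=O)c(OC)cc(OC)c1OC)O
F0 | step 5 | none | none
F4 | step 8 | (2R)-1-(2-acetoxy-3,3,5,6,6-pentamethoxycyclohexa-1,4-dien-1-yl)pentadecan-2-yl acetate | CCCCCCCCCCCCC[C@H](CC1=C(OC(C)=O)C(OC)(OC)C=C(OC)C1(OC)OC)OC(C)=O
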